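A direct plan would assemble the C6–C3–C6 chain first and close ring C last. The ring B methyl ketone A1 would be added as its lithium enolate to the brominated ring A aldehyde A2, the new C4 hydroxyl would be capped to give silyl ether A3, the C2 ketone would be reduced with a CBS oxazaborolidine to bromo alcohol A4, ring C would be closed by palladium-catalysed O1–C8a etherification to 4-silyloxyflavan A5, and C4 would be desilylated and reoxidised to the tetra-MOM flavanone A6 before acid unmasking.
Its weakest steps would be: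
- The C4 detour (hydroxyl made as a racemate in the aldol step, then silylated, desilylated and reoxidised): four operations would build nothing lasting and would make every intermediate an epimer pair.
- The CBS reduction that sets C2: the only stereocentre would rest on reagent control at a ketone flanked by an ortho-alkoxy aryl group and a branched chain carrying a stereocentre and Lewis-basic acetal oxygens.
- The ring C closure by C–O coupling: it needs oxidative addition into a di-ortho-substituted, electron-rich aryl bromide and reductive elimination from a secondary benzylic alkoxide that can lose a β-hydride, late in a sequence of about thirteen steps.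

**Retrosynthetic overview**
- Key disconnection C2–C1′: a rhodium-catalysed enantioselective conjugate arylation of the flat γ-pyrone ring C of chromone 9 (C2=C3–C4=O) with ring B boronic acid 16 joins the two prenylated halves, turns the pyrone into the dihydropyranone and sets C2, the only stereocentre, with C4 already a ketone.
- Ring order: ring A is bought (phloroacetophenone 1), ring C is closed on it first (O1–C2, step 4), and ring B (from 4,6-dibromoresorcinol 10) is attached last; nothing before step 8 holds the flavanone core.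
- Prenyl placement: C6 lies para to C8a, so the ring A prenyl group is delivered from the oxygen that becomes O1 by a para-Claisen–Cope shift (to C6, not C8); the ring B prenyl group replaces one of two equivalent bromines.
- The design has no C4 carbinol (no silyl on/off, no reoxidation, no epimer pairs), no reagent-controlled ketone reduction and no late C–O coupling; nine steps, six in the longest line.

Key step: step 8

Remark: ethoxymethyl (EOM) acetals protect all phenols; they should behave as MOM ethers in lithiation, in the thermal rearrangement and in acid cleavage, and are made from commercial chloromethyl ethyl ether.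
Remark: the sense of induction in step 8 is assigned by the accepted model for rhodium/diene additions to cyclic enones; the antipodal ligand is equally available should the sense prove opposite.

Step 1
Reactants: 1 2,4,6-trihydroxyacetophenone
Product: 2 1-[2,4-bis(ethoxymethoxy)-6-hydroxyphenyl]ethan-1-one
Conditions: EtOCH2Cl (2.2 equiv), i-Pr2NEt (2.5 equiv), CH2Cl2, 0 °C → rt
Reagents that add atoms: chloromethyl ethyl ether (EOMCl), CCOCCl
Why: Williamson-type O-alkylation should cap the para hydroxyl and one ortho hydroxyl, while the remaining hydroxyl, hydrogen-bonded to the acetyl group, stays free and is thereby singled out as the oxygen that later becomes O1.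

Step 2
Reactants: 2 1-[2,4-bis(ethoxymethoxy)-6-hydroxyphenyl]ethan-1-one; 3 3-methylbut-2-en-1-ol (prenol)
Product: 4 1-[2,4-bis(ethoxymethoxy)-6-[(3-methylbut-2-en-1-yl)oxy]phenyl]ethan-1-one
Conditions: PPh3 (1.5 equiv), diisopropyl azodicarboxylate (1.5 equiv), THF, 0 °C → rt
Reagents that add atoms: none
Why: Mitsunobu etherification should alkylate the chelated but acidic phenol at oxygen by SN2 attack on the phosphonium-activated primary allylic alcohol, which places the prenyl group on the future O1 under neutral conditions that spare the acetals.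

Step 3
Reactants: 4 1-[2,4-bis(ethoxymethoxy)-6-[(3-methylbut-2-en-1-yl)oxy]phenyl]ethan-1-one
Product: 7 1-[2,4-bis(ethoxymethoxy)-6-hydroxy-3-(3-methylbut-2-en-1-yl)phenyl]ethan-1-one, via ortho-dienone 5 (not isolated), via para-dienone 6 (not isolated)
Conditions: PhNEt2, 200 °C, argon
Reagents that add atoms: none
Why: Thermal para-Claisen–Cope rearrangement: a [3,3] shift of the aryl prenyl ether to the free ortho carbon gives dienone 5 with a reverse prenyl group, a second [3,3] (Cope) shift relays it as the normal prenyl group to the para carbon between the two acetal oxygens (dienone 6), and tautomerisation restores the phenol, so the prenyl group should end para to the freed hydroxyl (future C6, not C8), with the amine solvent buffering traces of acid.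

Step 4
Reactants: 7 1-[2,4-bis(ethoxymethoxy)-6-hydroxy-3-(3-methylbut-2-en-1-yl)phenyl]ethan-1-one
Product: 9 5,7-bis(ethoxymethoxy)-6-(3-methylbut-2-en-1-yl)-4H-chromen-4-one, via enaminone 8 (not isolated)
Conditions: Me2NCH(OMe)2 (3 equiv), toluene, 90 °C; evaporate; AcOH, 50 °C
Reagents that add atoms: N,N-dimethylformamide dimethyl acetal, COC(OC)N(C)C
Why: Enaminone route to chromones: condensation of the methyl ketone with the amide acetal gives vinylogous amide 8, and mild acid should trigger 6-endo addition of the only free phenol to the β-carbon and loss of dimethylamine, closing ring C (O1–C2) with the prenyl group at C6 and the aryl acetals intact.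

Step 5
Reactants: 10 4,6-dibromobenzene-1,3-diol (4,6-dibromoresorcinol)
Product: 11 1,5-dibromo-2,4-bis(ethoxymethoxy)benzene
Conditions: EtOCH2Cl (2.4 equiv), i-Pr2NEt (3 equiv), CH2Cl2, 0 °C → rt
Reagents that add atoms: chloromethyl ethyl ether (EOMCl), CCOCCl
Why: Williamson-type O-alkylation of both phenols, made more acidic by the ortho bromines, should give the bis-acetal whose oxygens later stabilise the ortho-lithio species.

Step 6
Reactants: 11 1,5-dibromo-2,4-bis(ethoxymethoxy)benzene; 12 prenyl bromide (1-bromo-3-methylbut-2-ene)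
Product: 14 1-bromo-2,4-bis(ethoxymethoxy)-5-(3-methylbut-2-en-1-yl)benzene, via aryllithium 13 (not isolated)
Conditions: n-BuLi (1.0 equiv), THF, −78 °C, 20 min; CuI (10 mol %); 12 (1.3 equiv), −78 → 0 °C
Reagents that add atoms: none
Why: Bromine–lithium exchange of one of the two equivalent bromines should give the acetal-chelated aryllithium 13, which is alkylated at the primary carbon of prenyl bromide under copper catalysis (SN2 allylic substitution) to give the linear prenyl arene.

Step 7
Reactants: 14 1-bromo-2,4-bis(ethoxymethoxy)-5-(3-methylbut-2-en-1-yl)benzene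
Product: 16 [2,4-bis(ethoxymethoxy)-5-(3-methylbut-2-en-1-yl)phenyl]boronic acid, via aryllithium 15 (not isolated)
Conditions: n-BuLi (1.05 equiv), THF, −78 °C, 20 min; B(OiPr)3 (1.5 equiv), −78 °C → rt; 1 M aq. HCl to pH 5–6, 0 °C
Reagents that add atoms: triisopropyl borate, CC(C)OB(OC(C)C)OC(C)C; water, O
Why: Second bromine–lithium exchange and electrophilic borylation: aryllithium 15 should add to the borate to form an ate complex that is hydrolysed at pH 5–6 to the boronic acid without cleaving the acetals.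

Step 8
Reactants: 9 5,7-bis(ethoxymethoxy)-6-(3-methylbut-2-en-1-yl)-4H-chromen-4-one; 16 [2,4-bis(ethoxymethoxy)-5-(3-methylbut-2-en-1-yl)phenyl]boronic acid
Product: 17 (2S)-2-[2,4-bis(ethoxymethoxy)-5-(3-methylbut-2-en-1-yl)phenyl]-5,7-bis(ethoxymethoxy)-6-(3-methylbut-2-en-1-yl)chroman-4-one
Conditions: [RhCl(C2H4)2]2 (2.5 mol %), (S,S)-Ph-bod* [(1S,4S)-2,5-diphenylbicyclo[2.2.2]octa-2,5-diene] (5.5 mol %), 16 (2.5 equiv, in three portions), aq. KOH (10 mol %), dioxane/H2O (10:1), 40 °C
Reagents that add atoms: none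
Why: Hayashi–Miyaura asymmetric 1,4-addition: the hydroxo complex of monovalent rhodium with the chiral diene transmetalates with boronic acid 16, the aryl–rhodium species binds one enantioface of the C2=C3 bond of chromone 9 and inserts it, and water protonates the resulting oxa-π-allyl rhodium enolate to release 17 and return the hydroxo complex. The closest known reaction type is the rhodium/chiral diene-catalysed conjugate addition of arylboronic acids to chromones, which gives 2-arylchroman-4-ones directly. No ring is closed: ring C, closed in step 4, is converted from the flat γ-pyrone into the dihydropyranone, and the C2–C1′ bond that joins the two prenylated halves is the only bond formed. The single stereocentre C2 is set under catalyst control: the (S,S) diene should shield the Si face of C2 so that the aryl group is delivered to the Re face, which corresponds to 2S. The step needs 1,4- over 1,2-addition and no reaction at the two trisubstituted prenyl alkenes, which do not insert into aryl–rhodium bonds; it also needs the product not to open by E1cB loss of O1, which is secured by sub-stoichiometric hydroxide and by the four capped phenols, so that neither a deactivating 7-phenoxide nor a chelated 2′-hydroxychalcone can form. The ortho-alkoxy boronic acid is used in excess and in portions to offset protodeboronation.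

Step 9
Reactants: 17 (2S)-2-[2,4-bis(ethoxymethoxy)-5-(3-methylbut-2-en-1-yl)phenyl]-5,7-bis(ethoxymethoxy)-6-(3-methylbut-2-en-1-yl)chroman-4-one
Product: 18 (2S)-2-[2,4-dihydroxy-5-(3-methylbut-2-en-1-yl)phenyl]-5,7-dihydroxy-6-(3-methylbut-2-en-1-yl)chroman-4-one (CNP0320454.1)
Conditions: HCl (0.5 M in MeOH), MeOH/THF (4:1), 0 °C → rt
Reagents that add atoms: none
Why: Acid-catalysed transacetalisation to methanol should free the four phenols under anhydrous, dilute and cool conditions chosen so that the prenyl alkenes do not add the neighbouring phenols and the C2–O1 bond, hence the 2S centre, is not ionised.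

**Compound list**
1 | 2,4,6-trihydroxyacetophenone (phloroacetophenone) | CC(=O)c1c(O)cc(O)cc1O | starting material
2 | 1-[2,4-bis(ethoxymethoxy)-6-hydroxyphenyl]ethan-1-one | CC(=O)c1c(O)cc(OCOCC)cc1OCOCC | intermediate
3 | 3-methylbut-2-en-1-ol (prenol) | CC(C)=CCO | starting material
4 | 1-[2,4-bis(ethoxymethoxy)-6-[(3-methylbut-2-en-1-yl)oxy]phenyl]ethan-1-one | CC(=O)c1c(OCC=C(C)C)cc(OCOCC)cc1OCOCC | intermediate
5 | rac-2-acetyl-3,5-bis(ethoxymethoxy)-6-(2-methylbut-3-en-2-yl)cyclohexa-2,4-dien-1-one (ortho-dienone) | CC(=O)C1=C(OCOCC)C=C(OCOCC)C(C(C)(C)C=C)C1=O | intermediate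
6 | rac-2-acetyl-3,5-bis(ethoxymethoxy)-4-(3-methylbut-2-en-1-yl)cyclohexa-2,5-dien-1-one (para-dienone) | CC(=O)C1=C(OCOCC)C(CC=C(C)C)C(OCOCC)=CC1=O | intermediate
7 | 1-[2,4-bis(ethoxymethoxy)-6-hydroxy-3-(3-methylbut-2-en-1-yl)phenyl]ethan-1-one | CC(=O)c1c(O)cc(OCOCC)c(CC=C(C)C)c1OCOCC | intermediate
8 | (E)-3-(dimethylamino)-1-[2,4-bis(ethoxymethoxy)-6-hydroxy-3-(3-methylbut-2-en-1-yl)phenyl]prop-2-en-1-one | CN(C)/C=C/C(=O)c1c(O)cc(OCOCC)c(CC=C(C)C)c1OCOCC | intermediate
9 | 5,7-bis(ethoxymethoxy)-6-(3-methylbut-2-en-1-yl)-4H-chromen-4-one | O=c1ccoc2cc(OCOCC)c(CC=C(C)C)c(OCOCC)c12 | intermediate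
10 | 4,6-dibromobenzene-1,3-diol (4,6-dibromoresorcinol) | Oc1cc(O)c(Br)cc1Br | starting material
11 | 1,5-dibromo-2,4-bis(ethoxymethoxy)benzene | CCOCOc1cc(OCOCC)c(Br)cc1Br | intermediate
12 | prenyl bromide (1-bromo-3-methylbut-2-ene) | CC(C)=CCBr | starting material
13 | [5-bromo-2,4-bis(ethoxymethoxy)phenyl]lithium | [Li]c1cc(Br)c(OCOCC)cc1OCOCC | intermediate
14 | 1-bromo-2,4-bis(ethoxymethoxy)-5-(3-methylbut-2-en-1-yl)benzene | CCOCOc1cc(OCOCC)c(CC=C(C)C)cc1Br | intermediate
15 | [2,4-bis(ethoxymethoxy)-5-(3-methylbut-2-en-1-yl)phenyl]lithium | [Li]c1cc(CC=C(C)C)c(OCOCC)cc1OCOCC | intermediate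
16 | [2,4-bis(ethoxymethoxy)-5-(3-methylbut-2-en-1-yl)phenyl]boronic acid | OB(O)c1cc(CC=C(C)C)c(OCOCC)cc1OCOCC | intermediate
17 | (2S)-2-[2,4-bis(ethoxymethoxy)-5-(3-methylbut-2-en-1-yl)phenyl]-5,7-bis(ethoxymethoxy)-6-(3-methylbut-2-en-1-yl)chroman-4-one | O=C1C[C@@H](c2cc(CC=C(C)C)c(OCOCC)cc2OCOCC)Oc2cc(OCOCC)c(CC=C(C)C)c(OCOCC)c21 | intermediate
18 | (2S)-2-[2,4-dihydroxy-5-(3-methylbut-2-en-1-yl)phenyl]-5,7-dihydroxy-6-(3-methylbut-2-en-1-yl)chroman-4-one | CC(C)=CCc1cc([C@@H]2CC(=O)c3c(cc(O)c(CC=C(C)C)c3O)O2)c(O)cc1O | target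

**Count**
Total steps: 9. Longest linear sequence: 6 (steps 1, 2, 3, 4, 8, 9).

**Steps most likely to fail**

1. Step 8 (conjugate arylation). The hindered, electron-rich aryl–rhodium species may insert the electron-rich pyrone too slowly, so that protodeboronation of the boronic acid or E1cB opening of ring C outruns product formation, or the facial selectivity may be poor. The fallback sets out from 7 and 14 and comes back at 17. Aryllithium 15, made from 14 as in step 7, would be quenched with DMF to give 2,4-bis(ethoxymethoxy)-5-(3-methylbut-2-en-1-yl)benzaldehyde F1. Claisen–Schmidt condensation of this aldehyde with ketone 7 (KOH, EtOH, rt) would give (E)-3-[2,4-bis(ethoxymethoxy)-5-(3-methylbut-2-en-1-yl)phenyl]-1-[2,4-bis(ethoxymethoxy)-6-hydroxy-3-(3-methylbut-2-en-1-yl)phenyl]prop-2-en-1-one F2. NaOAc in EtOH at reflux would close ring C by oxa-Michael addition to rac-2-[2,4-bis(ethoxymethoxy)-5-(3-methylbut-2-en-1-yl)phenyl]-5,7-bis(ethoxymethoxy)-6-(3-methylbut-2-en-1-yl)chroman-4-one F3. Kinetic resolution by asymmetric transfer hydrogenation (RuCl[(R,R)-TsDPEN](p-cymene), HCO2H/Et3N, EtOAc, rt) should reduce the 2R enantiomer to (2R,4R)-2-[2,4-bis(ethoxymethoxy)-5-(3-methylbut-2-en-1-yl)phenyl]-5,7-bis(ethoxymethoxy)-6-(3-methylbut-2-en-1-yl)chroman-4-ol F4, which is removed by chromatography, and leave 17.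

2. Step 3 (para-Claisen–Cope). Dienone 5 may tautomerise to the ortho phenol with a reverse prenyl group faster than it undergoes the Cope shift, or the acetals may be lost at 200 °C. The fallback moves prenylation to the chromone stage by cross-coupling; it sets out from 2 and comes back at 9. Ketone 2 would be treated as in step 4 to give, via (E)-3-(dimethylamino)-1-[2,4-bis(ethoxymethoxy)-6-hydroxyphenyl]prop-2-en-1-one F5, 5,7-bis(ethoxymethoxy)-4H-chromen-4-one F6. The peri acetal, activated by chelation to the C4 carbonyl, would be cleaved selectively (0.1 M HCl in MeOH, 0 °C) to 7-(ethoxymethoxy)-5-hydroxy-4H-chromen-4-one F7. Electrophilic iodination ortho to the free chelated 5-hydroxyl (BnNMe3·ICl2, CaCO3, CH2Cl2/MeOH, rt) should give 7-(ethoxymethoxy)-5-hydroxy-6-iodo-4H-chromen-4-one F8. Stille coupling with tributyl(3-methylbut-2-en-1-yl)stannane (Pd(PPh3)4, DMF, 80 °C) would give 7-(ethoxymethoxy)-5-hydroxy-6-(3-methylbut-2-en-1-yl)-4H-chromen-4-one F9, and O-alkylation (NaH, EtOCH2Cl, DMF) would return 9.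

3. Step 9 (acetal cleavage). The freed phenols may add to the neighbouring prenyl alkenes under acid (chromane formation), or the 2S centre may erode through reversible acid-mediated opening of ring C, which the 2′,4′-dioxygenated ring B assists. The fallback moves acetal cleavage to the two achiral fragments and ends with a fluoride-labile protecting group; it sets out from 9 and 14 and comes back at 18. Methanolic HCl would convert 9 into 5,7-dihydroxy-6-(3-methylbut-2-en-1-yl)-4H-chromen-4-one F10, and TBSOTf/2,6-lutidine would give 5,7-bis[(tert-butyldimethylsilyl)oxy]-6-(3-methylbut-2-en-1-yl)-4H-chromen-4-one F11. Methanolic HCl would convert 14 into 4-bromo-6-(3-methylbut-2-en-1-yl)benzene-1,3-diol F12, and TBSCl/imidazole would give 1-bromo-2,4-bis[(tert-butyldimethylsilyl)oxy]-5-(3-methylbut-2-en-1-yl)benzene F13. Miyaura borylation (B2pin2, PdCl2(dppf), KOAc, dioxane, 80 °C) would give 2-[2,4-bis[(tert-butyldimethylsilyl)oxy]-5-(3-methylbut-2-en-1-yl)phenyl]-4,4,5,5-tetramethyl-1,3,2-dioxaborolane F14. The conjugate arylation of step 8 (with K3PO4 in place of KOH) would join the silylated chromone and this boronate to (2S)-2-[2,4-bis[(tert-butyldimethylsilyl)oxy]-5-(3-methylbut-2-en-1-yl)phenyl]-5,7-bis[(tert-butyldimethylsilyl)oxy]-6-(3-methylbut-2-en-1-yl)chroman-4-one F15, and buffered fluoride (Et3N·3HF, THF, rt) should then give 18.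

**Further compounds**
F1 | step 8 | 2,4-bis(ethoxymethoxy)-5-(3-methylbut-2-en-1-yl)benzaldehyde | O=Cc1cc(CC=C(C)C)c(OCOCC)cc1OCOCC
F2 | step 8 | (E)-3-[2,4-bis(ethoxymethoxy)-5-(3-methylbut-2-en-1-yl)phenyl]-1-[2,4-bis(ethoxymethoxy)-6-hydroxy-3-(3-methylbut-2-en-1-yl)phenyl]prop-2-en-1-one | O=C(/C=C/c1cc(CC=C(C)C)c(OCOCC)cc1OCOCC)c1c(O)cc(OCOCC)c(CC=C(C)C)c1OCOCC
F3 | step 8 | rac-2-[2,4-bis(ethoxymethoxy)-5-(3-methylbut-2-en-1-yl)phenyl]-5,7-bis(ethoxymethoxy)-6-(3-methylbut-2-en-1-yl)chroman-4-one | O=C1CC(c2cc(CC=C(C)C)c(OCOCC)cc2OCOCC)Oc2cc(OCOCC)c(CC=C(C)C)c(OCOCC)c21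
F4 | step 8 | (2R,4R)-2-[2,4-bis(ethoxymethoxy)-5-(3-methylbut-2-en-1-yl)phenyl]-5,7-bis(ethoxymethoxy)-6-(3-methylbut-2-en-1-yl)chroman-4-ol | O[C@@H]1C[C@H](c2cc(CC=C(C)C)c(OCOCC)cc2OCOCC)Oc2cc(OCOCC)c(CC=C(C)C)c(OCOCC)c21
F5 | step 3 | (E)-3-(dimethylamino)-1-[2,4-bis(ethoxymethoxy)-6-hydroxyphenyl]prop-2-en-1-one | CN(C)/C=C/C(=O)c1c(O)cc(OCOCC)cc1OCOCC
F6 | step 3 | 5,7-bis(ethoxymethoxy)-4H-chromen-4-one | O=c1ccoc2cc(OCOCC)cc(OCOCC)c12
F7 | step 3 | 7-(ethoxymethoxy)-5-hydroxy-4H-chromen-4-one | O=c1ccoc2cc(OCOCC)cc(O)c12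
F8 | step 3 | 7-(ethoxymethoxy)-5-hydroxy-6-iodo-4H-chromen-4-one | O=c1ccoc2cc(OCOCC)c(I)c(O)c12
F9 | step 3 | 7-(ethoxymethoxy)-5-hydroxy-6-(3-methylbut-2-en-1-yl)-4H-chromen-4-one | O=c1ccoc2cc(OCOCC)c(CC=C(C)C)c(O)c12
F10 | step 9 | 5,7-dihydroxy-6-(3-methylbut-2-en-1-yl)-4H-chromen-4-one | O=c1ccoc2cc(O)c(CC=C(C)C)c(O)c12
F11 | step 9 | 5,7-bis[(tert-butyldimethylsilyl)oxy]-6-(3-methylbut-2-en-1-yl)-4H-chromen-4-one | O=c1ccoc2cc(O[Si](C)(C)C(C)(C)C)c(CC=C(C)C)c(O[Si](C)(C)C(C)(C)C)c12
F12 | step 9 | 4-bromo-6-(3-methylbut-2-en-1-yl)benzene-1,3-diol | Oc1cc(O)c(CC=C(C)C)cc1Br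
F13 | step 9 | 1-bromo-2,4-bis[(tert-butyldimethylsilyl)oxy]-5-(3-methylbut-2-en-1-yl)benzene | CC(C)(C)[Si](C)(C)Oc1cc(O[Si](C)(C)C(C)(C)C)c(CC=C(C)C)cc1Br
F14 | step 9 | 2-[2,4-bis[(tert-butyldimethylsilyl)oxy]-5-(3-methylbut-2-en-1-yl)phenyl]-4,4,5,5-tetramethyl-1,3,2-dioxaborolane | CC(C)=CCc1cc(B2OC(C)(C)C(C)(C)O2)c(O[Si](C)(C)C(C)(C)C)cc1O[Si](C)(C)C(C)(C)C
F15 | step 9 | (2S)-2-[2,4-bis[(tert-butyldimethylsilyl)oxy]-5-(3-methylbut-2-en-1-yl)phenyl]-5,7-bis[(tert-butyldimethylsilyl)oxy]-6-(3-methylbut-2-en-1-yl)chroman-4-one | O=C1C[C@@H](c2cc(CC=C(C)C)c(O[Si](C)(C)C(C)(C)C)cc2O[Si](C)(C)C(C)(C)C)Oc2cc(O[Si](C)(C)C(C)(C)C)c(CC=C(C)C)c(O[Si](C)(C)C(C)(C)C)c21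
A1 | direct plan | 1-[2,4-bis(methoxymethoxy)-5-(3-methylbut-2-en-1-yl)phenyl]ethan-1-one | CC(=O)c1cc(CC=C(C)C)c(OCOC)cc1OCOC
A2 | direct plan | 6-bromo-2,4-bis(methoxymethoxy)-3-(3-methylbut-2-en-1-yl)benzaldehyde | O=Cc1c(Br)cc(OCOC)c(CC=C(C)C)c1OCOC
A3 | direct plan | rac-3-[6-bromo-2,4-bis(methoxymethoxy)-3-(3-methylbut-2-en-1-yl)phenyl]-1-[2,4-bis(methoxymethoxy)-5-(3-methylbut-2-en-1-yl)phenyl]-3-[(tert-butyldimethylsilyl)oxy]propan-1-one | O=C(CC(O[Si](C)(C)C(C)(C)C)c1c(Br)cc(OCOC)c(CC=C(C)C)c1OCOC)c1cc(CC=C(C)C)c(OCOC)cc1OCOC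
A4 | direct plan | (1S,3RS)-3-[6-bromo-2,4-bis(methoxymethoxy)-3-(3-methylbut-2-en-1-yl)phenyl]-1-[2,4-bis(methoxymethoxy)-5-(3-methylbut-2-en-1-yl)phenyl]-3-[(tert-butyldimethylsilyl)oxy]propan-1-ol | O[C@@H](CC(O[Si](C)(C)C(C)(C)C)c1c(Br)cc(OCOC)c(CC=C(C)C)c1OCOC)c1cc(CC=C(C)C)c(OCOC)cc1OCOC
A5 | direct plan | (2S,4RS)-4-[(tert-butyldimethylsilyl)oxy]-2-[2,4-bis(methoxymethoxy)-5-(3-methylbut-2-en-1-yl)phenyl]-5,7-bis(methoxymethoxy)-6-(3-methylbut-2-en-1-yl)chromane | CC(C)(C)[Si](C)(C)OC1C[C@@H](c2cc(CC=C(C)C)c(OCOC)cc2OCOC)Oc2cc(OCOC)c(CC=C(C)C)c(OCOC)c21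
A6 | direct plan | (2S)-2-[2,4-bis(methoxymethoxy)-5-(3-methylbut-2-en-1-yl)phenyl]-5,7-bis(methoxymethoxy)-6-(3-methylbut-2-en-1-yl)chroman-4-one | O=C1C[C@@H](c2cc(CC=C(C)C)c(OCOC)cc2OCOC)Oc2cc(OCOC)c(CC=C(C)C)c(OCOC)c21
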